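Start from the slope.

| flask | X | L | temperature | remark | time |
|---|---|---|---|---|---|
| violet | 0.34 M | 1.25 M | 0 °C | run made earlier |  |
| grey | 0.75 M | 1.25 M | 33 °C | run made earlier |  |
| elm | 0.50 M | 1.25 M | 5 °C |  | 1.0 h |
| maple | 0.50 M | 1.25 M | 25 °C |  | 1.0 h |
| alder | 0.50 M | 1.25 M | 45 °C |  | 1.0 h |
| oak | 0.50 M | 1.25 M | −15 °C |  | 1.0 h |

- violet (time / min: G / %): 4.00: 0.8; 6.00: 0.3; 8.00: 0.4; 15.0: 1.4; 20.0: 0.8; 30.0: 2.2; 50.0: 2.9
- grey (time / min: G / %): 1.00: 1.1; 1.50: 1.1; 2.00: 0.7; 4.00: 3.6; 5.00: 3.7; 8.00: 5.6; 12.0: 7.8

(each reading ± 0.5 percentage points)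

- percentages count the X that a species holds: one J counts as two
- reactions considered so far: X + L -> G; X + L -> Q; X + L -> D; X + G -> J; L -> Z

* the flask that comes out highest in amount of G, in percent of the X charged, or "all alike" when all lie within 1.5 percentage points (elm / maple / alder / oak / all alike)
* G at the end, in percent of the X charged, elm
* G at the end, in percent of the X charged, maple
* G at the end, in percent of the X charged, alder
* G at the end, in percent of the X charged, oak

**Line yield.** A reading divided by its time is the mean slope of the curve up to that moment. Carried on to 1.0 h, it gives the percent of G a flask holds if that mean slope persists, a zero-order extrapolation. Violet gives 3.48% and grey 39.0%, a factor of 11.2 between their temperatures. The scatter of 0.5 percentage points sits on a violet reading of 2.9%, so this factor is a rough reading. I share it out evenly in its logarithm over the degrees. Maple at 25 °C then has 21.7%, and this is its line yield.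

**Beside grey.** Grey looks nearly like maple, with the same [L] of 1.25 M. Its [X] of 0.75 M against 0.50 M cancels for the step X + L -> G, since in percent of the X charged that gain follows [L] and the fraction of X left. Grey's last reading is 7.8%, and maple's line stands higher, because maple runs 5.00 times as long while its slope is lower by a factor of just 1.80.

**The error.** A straight line keeps one slope, as if X and L stayed at their charges. Counting G alone as a taker of X and leaving L aside, I reckon a mean X in maple of 89.1% of the charge, so the line shrinks to 19.4%. Q, D and J take X too, and L -> Z takes L, so I expect maple below this figure. The lines for elm, 5.02%, and oak, 1.16%, lose 2.51% and 0.580% of themselves by the same correction. Alder's line is 93.9%, which is no usable guide, so I leave alder unranked.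

**The forecast.** It gives 5.3% for elm, 20% for maple, 45% for alder and 1% for oak, and unlike me it ranks alder: “Alder should still be highest”. Its choice is alder.

**The result.** The highest flask is maple, at 12.8%; elm gives 5.28%, alder 1.27% against the forecast's 45%, and oak 0.832%. Maple has converted 40.0% of its X at the end, more than the 21.7% its line put into G, and its G stands at 59.0% of that line.

    X + L → G (k = 0.00450 M⁻¹ min⁻¹, Ea = 59.0 kJ mol⁻¹)
    X + L → Q (k = 0.00440 M⁻¹ min⁻¹, Ea = 60.0 kJ mol⁻¹)
    X + L → D (k = 8.00 × 10⁻⁴ M⁻¹ min⁻¹, Ea = 81.0 kJ mol⁻¹)
    X + G → J (k = 0.0210 M⁻¹ min⁻¹, Ea = 81.0 kJ mol⁻¹)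
    L → Z (k = 0.0130 min⁻¹, Ea = 86.0 kJ mol⁻¹)
    (constants at 25 °C)

**Second flask.** For oak's charge run at 10 °C, the line from maple's value gives 7.24%. The computed flask holds 7.53% of G, with 83% of its X left.

All runs are calculated on assumed constants; the scatter is artificial.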